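**Plan**

1. Numbering: ring A is C1 (acyl, prenyl), C2 (enone C=O), C3, C4 (bears O4), C5 (methyl, prenyl), C6 (C=O); ring B is O4–C8–C7 fused on the C3–C4 edge; C9 is the side-chain carbinol.
2. Retrosynthesis: cut C1–prenyl, then C5–prenyl (the step that dearomatises ring A), then C1–acyl, then ring B at C4–O4 and C3–C7. This leaves a C3≡C4 aryne (fragment 1) and a terminal C7–C8 epoxide carrying C9 (fragment 2).
3. Enabling feature: ring B is a 2-alkyl-2,3-dihydrofuran on the C3–C4 edge of a ring A that can be carried as a phloroglucinol ether. C3≡C4 can therefore be an aryne, and the C2 oxygen next to C3 sends the epoxide oxygen to C4 and the carbanion to C3.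
4. C8 and C9 carry the oxygen pattern of a syn-dioxygenated E-alkene. It is reached from the Z-alkene of nerol by epoxidation and inversion at C8; opening a geranyl epoxide at C8 would give the other diastereomer.
5. Forward: fragment 1 from 2,4,6-trihydroxybenzaldehyde (steps 1–5), fragment 2 from nerol (steps 6–9), ring B closed on the aromatic ring A (step 10), then acylation, unmasking and two prenylations (steps 11–14).
6. Stereochemistry: C9 and C8 from Sharpless epoxidation with D-(−)-tartrate plus Payne inversion at C8; C5 from a ligand-controlled allylic alkylation; C1 from substrate control, anti to the C5 prenyl group.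

Key step: step 10

Remark: enol 33 is drawn as one of its tautomers; the ligand antipode in step 13 is to be fixed by a matched/mismatched test with both commercial enantiomers.

**Route**

Step 1
Reactants: 1 2,4,6-trihydroxybenzaldehyde; 2 chloromethyl methyl ether
Product: 3 2-hydroxy-4,6-bis(methoxymethoxy)benzaldehyde
Conditions: MOMCl (2.2 equiv), i-Pr2NEt, CH2Cl2, 0 °C → rt
Reagents that add atoms: chloromethyl methyl ether, COCCl
Why: Williamson-type acetal protection takes the para hydroxyl and one ortho hydroxyl, while the last hydroxyl, hydrogen-bonded to the aldehyde, resists alkylation and so marks the oxygen that later becomes the triflate.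

Step 2
Reactants: 3 2-hydroxy-4,6-bis(methoxymethoxy)benzaldehyde; 4 N-bromosuccinimide
Product: 5 3-bromo-2-hydroxy-4,6-bis(methoxymethoxy)benzaldehyde
Conditions: NBS (1.0 equiv), CH2Cl2, −20 → 0 °C
Reagents that add atoms: N-bromosuccinimide, O=C1CCC(=O)N1Br
Why: electrophilic aromatic bromination should go ortho to the free phenol, since the other activated position is flanked by two acetal ethers.

Step 3
Reactants: 5 3-bromo-2-hydroxy-4,6-bis(methoxymethoxy)benzaldehyde; 6 ethyl chloroformate
Product: 8 2-bromo-3,5-bis(methoxymethoxy)-6-methylphenol, via aryl ethyl carbonate 7 (not isolated)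
Conditions: ClCO2Et, Et3N, THF, 0 °C; then NaBH4, H2O, 0 °C → rt
Reagents that add atoms: none
Why: reductive deoxygenation of a salicylaldehyde through its O-carbonate (hydride reduction, carbonate transfer, loss of ethyl carbonate to an ortho-quinone methide, second hydride addition) gives the ortho-cresol without acid, so the acetals survive.

Step 4
Reactants: 8 2-bromo-3,5-bis(methoxymethoxy)-6-methylphenol; 9 hexamethyldisilazane
Product: 10 [2-bromo-3,5-bis(methoxymethoxy)-6-methylphenoxy](trimethyl)silane
Conditions: (Me3Si)2NH, THF, 70 °C; volatiles removed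
Reagents that add atoms: hexamethyldisilazane, C[Si](C)(C)N[Si](C)(C)C
Why: O-silylation of the hindered phenol with the disilazane needs no added base and leaves only ammonia.

Step 5
Reactants: 10 [2-bromo-3,5-bis(methoxymethoxy)-6-methylphenoxy](trimethyl)silane; 11 trifluoromethanesulfonic anhydride
Product: 13 3,5-bis(methoxymethoxy)-2-methyl-6-(trimethylsilyl)phenyl trifluoromethanesulfonate, via lithium 2-silylphenoxide 12 (not isolated)
Conditions: n-BuLi, THF, −78 °C; then Tf2O, −78 → 0 °C
Reagents that add atoms: trifluoromethanesulfonic anhydride, O=S(=O)(OS(=O)(=O)C(F)(F)F)C(F)(F)F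
Why: bromine–lithium exchange triggers a retro-Brook 1,3-shift of silicon from oxygen to C3 and the phenoxide is then triflated, the standard entry to ortho-silylaryl triflates.

Step 6
Reactants: 14 nerol; 15 tert-butyl hydroperoxide
Product: 16 [(2R,3S)-3-methyl-3-(4-methylpent-3-en-1-yl)oxiran-2-yl]methanol
Conditions: Ti(OiPr)4 (10 mol %), D-(−)-diethyl tartrate (12 mol %), t-BuOOH, 4 Å MS, CH2Cl2, −20 °C
Reagents that add atoms: tert-butyl hydroperoxide, CC(C)(C)OO
Why: Sharpless asymmetric epoxidation, in which the D-tartrate catalyst selects the face of the Z-allylic alcohol that fixes C9 as S and sets C8 provisionally.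

Step 7
Reactants: 16 [(2R,3S)-3-methyl-3-(4-methylpent-3-en-1-yl)oxiran-2-yl]methanol; 17 thiophenol
Product: 19 (2R,3S)-3,7-dimethyl-1-(phenylsulfanyl)oct-6-ene-2,3-diol, via sodium epoxy alkoxide 18 (not isolated)
Conditions: PhSH, NaOH (0.5 M aq.), t-BuOH, 75 °C
Reagents that add atoms: thiophenol, Sc1ccccc1
Why: Payne rearrangement, in which the C7 alkoxide displaces the epoxide oxygen at C8 with inversion and thiolate traps the terminal epoxide at C7 irreversibly, which sets the final C8 configuration.

Step 8
Reactants: 19 (2R,3S)-3,7-dimethyl-1-(phenylsulfanyl)oct-6-ene-2,3-diol; 20 trimethyloxonium tetrafluoroborate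
Product: 22 (2S)-6-methyl-2-[(2S)-oxiran-2-yl]hept-5-en-2-ol, via methylphenylsulfonium salt 21 (not isolated)
Conditions: Me3OBF4, CH2Cl2, 0 °C → rt; then NaOH (10% aq.), 0 °C, short contact
Reagents that add atoms: none
Why: S-methylation turns the sulfide into a leaving group and the C8 alkoxide closes the terminal epoxide by 3-exo-tet displacement at C7, so neither stereocentre is touched.

Step 9
Reactants: 22 (2S)-6-methyl-2-[(2S)-oxiran-2-yl]hept-5-en-2-ol; 23 triethylsilyl trifluoromethanesulfonate
Product: 24 triethyl({(2S)-6-methyl-2-[(2S)-oxiran-2-yl]hept-5-en-2-yl}oxy)silane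
Conditions: TESOTf, 2,6-lutidine, CH2Cl2, −78 °C
Reagents that add atoms: triethylsilyl trifluoromethanesulfonate, CC[Si](CC)(CC)OS(=O)(=O)C(F)(F)F
Why: silyl triflate silylation of the tertiary alcohol under buffered low-temperature conditions spares the epoxide and removes the hydroxyl that would otherwise be arylated in step 10.

Step 10
Reactants: 13 3,5-bis(methoxymethoxy)-2-methyl-6-(trimethylsilyl)phenyl trifluoromethanesulfonate; 24 triethyl({(2S)-6-methyl-2-[(2S)-oxiran-2-yl]hept-5-en-2-yl}oxy)silane
Product: 28 triethyl({(2S)-2-[(2S)-4,6-bis(methoxymethoxy)-7-methyl-2,3-dihydro-1-benzofuran-2-yl]-6-methylhept-5-en-2-yl}oxy)silane, via aryne 25 (not isolated), via oxiranium zwitterion 26 (not isolated), via bromoalkyl aryl anion 27 (not isolated)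
Conditions: Bu4N+ Ph3SiF2− (TBAT, 1.5 equiv), n-Bu4NBr (1.0 equiv), 24 (2 equiv), THF, 0 °C → rt, slow addition of 13
Reagents that add atoms: none
Why: Proposed new method: fluoride attacks silicon in 13 and 1,2-elimination of triflate gives aryne 25, the epoxide oxygen of 24 adds to C4 to give zwitterion 26, bromide opens the O-aryl oxiranium at the primary carbon C7, and the C3 carbanion of 27 displaces that bromide to form the C3–C7 bond. The closest known reactions are the insertion of arynes into the C–O bond of benzylic epoxides, three-component couplings of arynes with cyclic ethers and an external nucleophile, and Parham-type cyclisation of ortho-metalated aryl ethers onto alkyl halides. The bromide relay is added because the carbanion of 26 is joined to the oxonium through C4 alone and cannot reach C7 from the side opposite the departing oxygen, so direct collapse would need ionisation, which a non-benzylic epoxide does not offer at C7. Ring B closes by 5-exo-tet substitution. No stereocentre is formed: C8 keeps its configuration because the C8–O4 bond is never broken, and C9 is a spectator. The step needs oxygen at C4 and carbon at C3, which the C2 acetal oxygen secures by polarising the aryne so that the nucleophile adds to the distal carbon, and it needs opening at C7 and not at C8, which the neopentyl-like shielding of C8 and the inductively destabilising silyloxy group on C9 secure.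

Step 11
Reactants: 28 triethyl({(2S)-2-[(2S)-4,6-bis(methoxymethoxy)-7-methyl-2,3-dihydro-1-benzofuran-2-yl]-6-methylhept-5-en-2-yl}oxy)silane; 29 N-methoxy-N-methyl-2-methylpropanamide
Product: 30 1-[(2S)-4,6-bis(methoxymethoxy)-7-methyl-2-{(2S)-6-methyl-2-[(triethylsilyl)oxy]hept-5-en-2-yl}-2,3-dihydro-1-benzofuran-5-yl]-2-methylpropan-1-one
Conditions: n-BuLi, THF, 0 °C; then 29, 0 °C → rt
Reagents that add atoms: N-methoxy-N-methyl-2-methylpropanamide, CC(C)C(=O)N(C)OC
Why: directed ortho-metalation at C1, the only ring hydrogen and flanked by two acetal ethers, followed by Weinreb ketone synthesis, whose chelated tetrahedral intermediate prevents over-addition.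

Step 12
Reactants: 30 1-[(2S)-4,6-bis(methoxymethoxy)-7-methyl-2-{(2S)-6-methyl-2-[(triethylsilyl)oxy]hept-5-en-2-yl}-2,3-dihydro-1-benzofuran-5-yl]-2-methylpropan-1-one
Product: 31 1-{(2S)-4,6-dihydroxy-2-[(2S)-2-hydroxy-6-methylhept-5-en-2-yl]-7-methyl-2,3-dihydro-1-benzofuran-5-yl}-2-methylpropan-1-one
Conditions: HCl (1.25 M in MeOH), rt → 40 °C, stopped once all three groups are gone
Reagents that add atoms: none
Why: acid-catalysed transacetalisation to methanol removes both methoxymethyl ethers, which the ortho carbonyl activates, and the same medium solvolyses the triethylsilyl ether, so one operation frees all three hydroxyls.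

Step 13
Reactants: 31 1-{(2S)-4,6-dihydroxy-2-[(2S)-2-hydroxy-6-methylhept-5-en-2-yl]-7-methyl-2,3-dihydro-1-benzofuran-5-yl}-2-methylpropan-1-one; 32 3-methylbut-2-en-1-yl acetate
Product: 33 (2S,7S)-4-hydroxy-2-[(2S)-2-hydroxy-6-methylhept-5-en-2-yl]-7-methyl-7-(3-methylbut-2-en-1-yl)-5-(2-methylpropanoyl)-2,3-dihydro-1-benzofuran-6(7H)-one
Conditions: Pd2(dba)3 (2.5 mol %), (R,R)-DACH-phenyl Trost ligand (7.5 mol %), prenyl acetate (1.05 equiv), Cs2CO3, toluene, 0 °C → rt
Reagents that add atoms: 3-methylbut-2-en-1-yl acetate, CC(C)=CCOC(C)=O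
Why: Tsuji–Trost allylic alkylation of the phenoxide with dearomatisation, in which C5 attacks the unsubstituted terminus of the π-prenyl complex (C5 attack keeps the C3=C4 enol ether inside ring B, whereas C3 attack would put a quaternary centre at the ring fusion) and the chiral ligand is relied on to deliver the prenyl group anti to the C8 side chain to give 5S.

Step 14
Reactants: 33 (2S,7S)-4-hydroxy-2-[(2S)-2-hydroxy-6-methylhept-5-en-2-yl]-7-methyl-7-(3-methylbut-2-en-1-yl)-5-(2-methylpropanoyl)-2,3-dihydro-1-benzofuran-6(7H)-one; 32 3-methylbut-2-en-1-yl acetate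
Product: 34 (2S,5R,7S)-2-[(2S)-2-hydroxy-6-methylhept-5-en-2-yl]-7-methyl-5,7-bis(3-methylbut-2-en-1-yl)-5-(2-methylpropanoyl)-2,3-dihydro-1-benzofuran-4,6(5H,7H)-dione
Conditions: Pd(PPh3)4 (5 mol %), prenyl acetate (1.5 equiv), K2CO3, THF, rt → 40 °C
Reagents that add atoms: 3-methylbut-2-en-1-yl acetate, CC(C)=CCOC(C)=O
Why: Tsuji–Trost alkylation of the triketone enolate at its central carbon C1, where any O-prenyl ether re-ionises under the catalyst and the electrophile should enter anti to the larger C5 substituent (prenyl, not methyl) to set C1 as R.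

**Compound list**

1 | 2,4,6-trihydroxybenzaldehyde | O=Cc1c(O)cc(O)cc1O | starting material
2 | chloromethyl methyl ether | COCCl | starting material
3 | 2-hydroxy-4,6-bis(methoxymethoxy)benzaldehyde | O=Cc1c(O)cc(OCOC)cc1OCOC | intermediate
4 | N-bromosuccinimide | O=C1CCC(=O)N1Br | starting material
5 | 3-bromo-2-hydroxy-4,6-bis(methoxymethoxy)benzaldehyde | O=Cc1c(O)c(Br)c(OCOC)cc1OCOC | intermediate
6 | ethyl chloroformate | CCOC(=O)Cl | starting material
7 | 2-bromo-6-formyl-3,5-bis(methoxymethoxy)phenyl ethyl carbonate | CCOC(=O)Oc1c(Br)c(OCOC)cc(OCOC)c1C=O | intermediate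
8 | 2-bromo-3,5-bis(methoxymethoxy)-6-methylphenol | Cc1c(O)c(Br)c(OCOC)cc1OCOC | intermediate
9 | hexamethyldisilazane | C[Si](C)(C)N[Si](C)(C)C | starting material
10 | [2-bromo-3,5-bis(methoxymethoxy)-6-methylphenoxy](trimethyl)silane | Cc1c(O[Si](C)(C)C)c(Br)c(OCOC)cc1OCOC | intermediate
11 | trifluoromethanesulfonic anhydride | O=S(=O)(OS(=O)(=O)C(F)(F)F)C(F)(F)F | starting material
12 | lithium 3,5-bis(methoxymethoxy)-2-methyl-6-(trimethylsilyl)phenoxide | Cc1c([O-])c([Si](C)(C)C)c(OCOC)cc1OCOC.[Li+] | intermediate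
13 | 3,5-bis(methoxymethoxy)-2-methyl-6-(trimethylsilyl)phenyl trifluoromethanesulfonate | Cc1c(OCOC)cc(OCOC)c([Si](C)(C)C)c1OS(=O)(=O)C(F)(F)F | intermediate
14 | nerol, (2Z)-3,7-dimethylocta-2,6-dien-1-ol | CC(C)=CCC/C(C)=C\CO | starting material
15 | tert-butyl hydroperoxide | CC(C)(C)OO | starting material
16 | [(2R,3S)-3-methyl-3-(4-methylpent-3-en-1-yl)oxiran-2-yl]methanol | CC(C)=CCC[C@]1(C)O[C@@H]1CO | intermediate
17 | thiophenol | Sc1ccccc1 | starting material
18 | sodium (2S)-6-methyl-2-[(2S)-oxiran-2-yl]hept-5-en-2-olate | CC(C)=CCC[C@](C)([O-])[C@@H]1CO1.[Na+] | intermediate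
19 | (2R,3S)-3,7-dimethyl-1-(phenylsulfanyl)oct-6-ene-2,3-diol | CC(C)=CCC[C@](C)(O)[C@@H](O)CSc1ccccc1 | intermediate
20 | trimethyloxonium tetrafluoroborate | C[O+](C)C.F[B-](F)(F)F | starting material
21 | [(2R,3S)-2,3-dihydroxy-3,7-dimethyloct-6-en-1-yl](methyl)phenylsulfonium tetrafluoroborate | CC(C)=CCC[C@](C)(O)[C@@H](O)C[S+](C)c1ccccc1.F[B-](F)(F)F | intermediate
22 | (2S)-6-methyl-2-[(2S)-oxiran-2-yl]hept-5-en-2-ol | CC(C)=CCC[C@](C)(O)[C@@H]1CO1 | intermediate
23 | triethylsilyl trifluoromethanesulfonate | CC[Si](CC)(CC)OS(=O)(=O)C(F)(F)F | starting material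
24 | triethyl({(2S)-6-methyl-2-[(2S)-oxiran-2-yl]hept-5-en-2-yl}oxy)silane | CC(C)=CCC[C@](C)(O[Si](CC)(CC)CC)[C@@H]1CO1 | intermediate
25 | 4,6-bis(methoxymethoxy)-3-methylbenzyne (the C3≡C4 aryne) | CC1=C(OCOC)C=C(OCOC)C#C1 | intermediate
26 | zwitterion with the epoxide oxygen of 24 bonded to C4 as an oxiranium and a carbanion at C3 | CC(C)=CCC[C@](C)(O[Si](CC)(CC)CC)[C@@H]1C[O+]1c1[c-]c(OCOC)cc(OCOC)c1C | intermediate
27 | tetrabutylammonium salt of the C3 carbanion of the aryl (2R,3S)-1-bromo-3,7-dimethyl-3-[(triethylsilyl)oxy]oct-6-en-2-yl ether | CC(C)=CCC[C@](C)(O[Si](CC)(CC)CC)[C@H](CBr)Oc1[c-]c(OCOC)cc(OCOC)c1C.CCCC[N+](CCCC)(CCCC)CCCC | intermediate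
28 | triethyl({(2S)-2-[(2S)-4,6-bis(methoxymethoxy)-7-methyl-2,3-dihydro-1-benzofuran-2-yl]-6-methylhept-5-en-2-yl}oxy)silane | CC(C)=CCC[C@](C)(O[Si](CC)(CC)CC)[C@@H]1Cc2c(O1)c(C)c(OCOC)cc2OCOC | intermediate
29 | N-methoxy-N-methyl-2-methylpropanamide | CC(C)C(=O)N(C)OC | starting material
30 | 1-[(2S)-4,6-bis(methoxymethoxy)-7-methyl-2-{(2S)-6-methyl-2-[(triethylsilyl)oxy]hept-5-en-2-yl}-2,3-dihydro-1-benzofuran-5-yl]-2-methylpropan-1-one | CC(C)=CCC[C@](C)(O[Si](CC)(CC)CC)[C@@H]1Cc2c(O1)c(C)c(OCOC)c(C(=O)C(C)C)c2OCOC | intermediate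
31 | 1-{(2S)-4,6-dihydroxy-2-[(2S)-2-hydroxy-6-methylhept-5-en-2-yl]-7-methyl-2,3-dihydro-1-benzofuran-5-yl}-2-methylpropan-1-one | CC(C)=CCC[C@](C)(O)[C@@H]1Cc2c(O1)c(C)c(O)c(C(=O)C(C)C)c2O | intermediate
32 | 3-methylbut-2-en-1-yl acetate (prenyl acetate) | CC(C)=CCOC(C)=O | starting material
33 | (2S,7S)-4-hydroxy-2-[(2S)-2-hydroxy-6-methylhept-5-en-2-yl]-7-methyl-7-(3-methylbut-2-en-1-yl)-5-(2-methylpropanoyl)-2,3-dihydro-1-benzofuran-6(7H)-one | CC(C)=CCC[C@](C)(O)[C@@H]1CC2=C(O1)[C@](C)(CC=C(C)C)C(=O)C(C(=O)C(C)C)=C2O | intermediate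
34 | (2S,5R,7S)-2-[(2S)-2-hydroxy-6-methylhept-5-en-2-yl]-7-methyl-5,7-bis(3-methylbut-2-en-1-yl)-5-(2-methylpropanoyl)-2,3-dihydro-1-benzofuran-4,6(5H,7H)-dione (CNP0155474.1) | CC(C)=CCC[C@](C)(O)[C@@H]1CC2=C(O1)[C@](C)(CC=C(C)C)C(=O)[C@](CC=C(C)C)(C(=O)C(C)C)C2=O | target

**Step count and risks**

Total step count: 14. Longest linear sequence: 10 steps (steps 1–5 and 10–14); the epoxide branch (steps 6–9) joins at step 10.

Steps most likely to fail:

Step 10. The aryne may be consumed by fluoride, bromide or the side-chain alkene before the weakly nucleophilic epoxide oxygen adds, or the zwitterion may decay by internal proton transfer to an aryl enol ether before bromide opens it. The fallback uses known chemistry, sets out from bromophenol 8 and epoxide 24, and comes back at 28. Bromophenol 8 would be doubly lithiated (n-BuLi, 2.2 equiv, THF, −78 °C) and the aryllithium used to open 24 at its terminal carbon with BF3·OEt2. This forms C3–C7 first and gives (2S,3S)-1-[2-hydroxy-4,6-bis(methoxymethoxy)-3-methylphenyl]-3,7-dimethyl-3-[(triethylsilyl)oxy]oct-6-en-2-ol F1. Phenol-selective triflation (PhNTf2, K2CO3, THF) would give 2-{(2S,3S)-2-hydroxy-3,7-dimethyl-3-[(triethylsilyl)oxy]oct-6-en-1-yl}-3,5-bis(methoxymethoxy)-6-methylphenyl trifluoromethanesulfonate F2. Intramolecular Buchwald–Hartwig etherification (Pd(OAc)2, 2-(di-tert-butylphosphino)-1,1'-binaphthyl, Cs2CO3, toluene, 80 °C) would then join the C8 oxygen to C4 and return to 28 with C8 untouched.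

Step 13. Alkylation may occur at C3 or at oxygen instead of C5, or facial discrimination at C5 may be weak if the ligand and the remote C8 centre oppose one another. The fallback sets out from 31 and comes back at 33. It replaces attack on a π-allyl palladium complex by direct SN2 alkylation inside a chiral ion pair: prenyl bromide, CsOH·H2O, N-(9-anthracenylmethyl)cinchoninium or -cinchonidinium bromide, toluene–CHCl3, −40 °C, with both pseudoenantiomeric salts available and the one that gives 5S chosen by trial. It makes no new compound (F0).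

Step 14. O-prenylation may fail to funnel to carbon at the congested triacyl centre, or discrimination between the faces syn and anti to the C5 prenyl group may be weak. The fallback sets out from 33 and comes back at 34. The enol would be deprotonated with LiN(SiMe3)2 (THF, −78 °C) and the chelated lithium enolate alkylated with prenyl bromide (−78 → 0 °C). This tight SN2 transition state on a metal-bound enolate should feel the C5 substituents more strongly than outer-sphere attack on a π-allyl complex. It makes no new compound (F0).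

**Further compounds**

F1 | step 10 | (2S,3S)-1-[2-hydroxy-4,6-bis(methoxymethoxy)-3-methylphenyl]-3,7-dimethyl-3-[(triethylsilyl)oxy]oct-6-en-2-ol | CC(C)=CCC[C@](C)(O[Si](CC)(CC)CC)[C@@H](O)Cc1c(O)c(C)c(OCOC)cc1OCOC
F2 | step 10 | 2-{(2S,3S)-2-hydroxy-3,7-dimethyl-3-[(triethylsilyl)oxy]oct-6-en-1-yl}-3,5-bis(methoxymethoxy)-6-methylphenyl trifluoromethanesulfonate | CC(C)=CCC[C@](C)(O[Si](CC)(CC)CC)[C@@H](O)Cc1c(OS(=O)(=O)C(F)(F)F)c(C)c(OCOC)cc1OCOC
F0 | step 13 | none | none
F0 | step 14 | none | none
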